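**Retrosynthetic overview**
- Tomentodione P ⇐ Mitsunobu inversion at C5 ⇐ 5-epi-alcohol ⇐ aluminium-amide isomerisation of a 4,5-epoxide (the epoxide ring is opened last).
- The dihydropyran, the only ring built, ⇐ cyclodehydration of a C8 tertiary alcohol onto a trione carbonyl.
- Key C–C bond, trione C-2 to the isobutyl-bearing carbon C4′ ⇐ addition of the electrophilic radical of 2-bromosyncarpic acid (an enolonium-type form of a carbon that normally reacts as the nucleophile) to a (Z)-alkene.
- That (Z)-allylic tertiary alcohol ⇐ Z-Wittig ⇐ α-hydroxy aldehyde ⇐ osmylation of (−)-caryophyllene oxide, which fixes the C8–O bond.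
- Cyclobutane and nine-membered ring come with caryophyllene oxide, the trione ring with syncarpic acid.

Assumption: caryophyllane numbering is used (C1/C9 ring fusion, C4 methyl-bearing, C8 spiro carbon, C13 its exocyclic carbon = chromene C3′, C4′ = isobutyl-bearing carbon), and syncarpic acid is bought as a catalogue chemical.

Step 1
Reactants: 1 (−)-caryophyllene oxide, (1R,4R,5R,9S)-4,5-epoxycaryophyll-8(13)-ene
Product: 2 (1R,4R,5R,8R,9S)-4,5-epoxycaryophyllane-8,13-diol
Conditions: OsO4 (2 mol%), NMO (1.5 equiv), acetone/H2O 5:1, rt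
Reagents that add atoms: N-methylmorpholine N-oxide C[N+]1([O-])CCOCC1; water O; OsO4 O=[Os](=O)(=O)=O (catalytic carrier of both oxygens)
Why: Upjohn dihydroxylation hits the only alkene while the epoxide survives the neutral medium, and syn-addition on the open outer face of the exocyclic methylene fixes the C8 oxygen on the side it occupies in the target (new stereocentre C8).

Step 2
Reactants: 2 (1R,4R,5R,8R,9S)-4,5-epoxycaryophyllane-8,13-diol
Product: 3 (1R,4R,5R,8R,9S)-4,5-epoxy-8-hydroxycaryophyllan-13-al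
Conditions: IBX (1.5 equiv), DMSO, rt
Reagents that add atoms: none
Why: IBX oxidation turns the primary carbinol of the 1,2-diol into the aldehyde without glycol cleavage and leaves the tertiary alcohol and the epoxide alone, while C8 carries no hydrogen and cannot epimerise.

Step 3
Reactants: 3 (1R,4R,5R,8R,9S)-4,5-epoxy-8-hydroxycaryophyllan-13-al; 4 (3-methylbutyl)triphenylphosphonium bromide
Product: 6 (1R,4R,5R,8S,9S,13Z)-4,5-epoxy-13-(3-methylbutylidene)caryophyllan-8-ol, via phosphonium ylide 5 (not isolated)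
Conditions: 4 (2.5 equiv), NaN(SiMe3)2 (2.4 equiv), THF, −78 °C; then 3, −78 °C → rt
Reagents that add atoms: none
Why: Salt-free Wittig olefination with a non-stabilised ylide runs through the kinetic cis-oxaphosphetane and gives the (Z)-alkene, the excess ylide covering the free tertiary hydroxyl as its sodium alkoxide.

Step 4
Reactants: 7 syncarpic acid, 2,2,4,4-tetramethylcyclohexane-1,3,5-trione
Product: 8 2-bromosyncarpic acid, 6-bromo-2,2,4,4-tetramethylcyclohexane-1,3,5-trione
Conditions: NBS (1.0 equiv), CH2Cl2, 0 °C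
Reagents that add atoms: N-bromosuccinimide O=C1CCC(=O)N1Br
Why: Electrophilic bromination of the enol of the β-triketone by NBS stops at the monobromide because the product is itself a deactivated, hydrogen-bonded enol.

Step 5
Reactants: 6 (1R,4R,5R,8S,9S,13Z)-4,5-epoxy-13-(3-methylbutylidene)caryophyllan-8-ol; 8 2-bromosyncarpic acid
Product: 10 (1R,4R,5R,8S,9S,4′S)-4,5-epoxy-4′-isobutyl-6′,6′,8′,8′-tetramethyl-3′,4′-dihydrospiro[13-norcaryophyllane-8,2′-chromene]-5′,7′(6′H,8′H)-dione, via hydroxy-trione 9 (not isolated)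
Conditions: 8 (2 equiv), Bu3SnH (2.2 equiv, syringe pump), Et3B (0.3 equiv)/air, toluene, 0 °C → rt; then PPTS (10 mol%), 4 Å molecular sieves, CH2Cl2, 40 °C
Reagents that add atoms: none
Why: Proposed new method: Bu3Sn• abstracts bromine from 8 and the electrophilic trione radical (the enolonium-type form of a carbon that is otherwise a nucleophile, here bonded to an alkene carbon that is itself a π-nucleophile) adds to the alkene carbon remote from quaternary C8, with A(1,3) strain in the (Z)-alkene holding the C8–OH in the alkene plane so that attack comes anti to the bulky cyclobutane-bearing C9 arm and sets C4′ as S, after which the C13 radical takes hydrogen from Bu3SnH and mild acid closes the tertiary alcohol onto the adjacent trione carbonyl (hemiketal, loss of water, C8–O retained); the closest known reactions are tin-hydride (Giese-type) additions of α-halo-1,3-dicarbonyl radicals to alkenes and Mn(OAc)3-mediated additions of cyclic 1,3-dione radicals to alkenes.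

Step 6
Reactants: 10 (1R,4R,5R,8S,9S,4′S)-4,5-epoxy-4′-isobutyl-6′,6′,8′,8′-tetramethyl-3′,4′-dihydrospiro[13-norcaryophyllane-8,2′-chromene]-5′,7′(6′H,8′H)-dione
Product: 11 5-epi-tomentodione P, (1R,3Z,5R,8S,9S,4′S)-5-hydroxy-4′-isobutyl-6′,6′,8′,8′-tetramethyl-3′,4′-dihydrospiro[13-norcaryophyll-3-ene-8,2′-chromene]-5′,7′(6′H,8′H)-dione
Conditions: Et2AlCl + lithium 2,2,6,6-tetramethylpiperidide (4 equiv each, giving diethylaluminium 2,2,6,6-tetramethylpiperidide), toluene, 0 °C → rt
Reagents that add atoms: none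
Why: Yamamoto epoxide-to-allylic-alcohol isomerisation (syn β-elimination in a cyclic Al–O–C–C–H array) in which the hindered amide takes the C3 proton, the one cis to the epoxide hydrogen, so that the C4–O bond breaks to the ring (3Z)-alkene while the C5–O bond keeps its R configuration and the two hindered, non-enolisable carbonyls are left alone.

Step 7
Reactants: 11 5-epi-tomentodione P
Product: 13 Tomentodione P, via 4-nitrobenzoate 12 (not isolated)
Conditions: PPh3, DIAD, 4-nitrobenzoic acid (3 equiv each), THF, 0 °C → rt; then MeOH, K2CO3 (0.5 equiv), rt, same flask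
Reagents that add atoms: 4-nitrobenzoic acid OC(=O)c1ccc(cc1)[N+](=O)[O-]
Why: Mitsunobu reaction in which SN2 attack of the carboxylate on the oxyphosphonium inverts C5 from R to S, and mild methanolysis of the activated ester then frees the alcohol without touching the vinylogous ester.

**Compound list**
1 | (−)-caryophyllene oxide, (1R,4R,5R,9S)-4,5-epoxycaryophyll-8(13)-ene | C[C@@]12CC[C@@H]3[C@H](CC3(C)C)C(=C)CC[C@H]1O2 | starting material
2 | (1R,4R,5R,8R,9S)-4,5-epoxycaryophyllane-8,13-diol | C[C@@]12CC[C@@H]3[C@H](CC3(C)C)[C@](O)(CC[C@H]1O2)CO | intermediate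
3 | (1R,4R,5R,8R,9S)-4,5-epoxy-8-hydroxycaryophyllan-13-al | C[C@@]12CC[C@@H]3[C@H](CC3(C)C)[C@](O)(CC[C@H]1O2)C=O | intermediate
4 | (3-methylbutyl)triphenylphosphonium bromide | CC(C)CC[P+](c1ccccc1)(c1ccccc1)c1ccccc1.[Br-] | starting material
5 | (3-methylbutylidene)triphenylphosphorane | CC(C)CC=P(c1ccccc1)(c1ccccc1)c1ccccc1 | intermediate
6 | (1R,4R,5R,8S,9S,13Z)-4,5-epoxy-13-(3-methylbutylidene)caryophyllan-8-ol | C[C@@]12CC[C@@H]3[C@H](CC3(C)C)[C@](O)(CC[C@H]1O2)/C=C\CC(C)C | intermediate
7 | syncarpic acid, 2,2,4,4-tetramethylcyclohexane-1,3,5-trione | CC1(C)C(=O)CC(=O)C(C)(C)C1=O | starting material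
8 | 2-bromosyncarpic acid, 6-bromo-2,2,4,4-tetramethylcyclohexane-1,3,5-trione | CC1(C)C(=O)C(Br)C(=O)C(C)(C)C1=O | intermediate
9 | (1R,4R,5R,8S,9S)-4,5-epoxy-13-[(1S)-3-methyl-1-(3,3,5,5-tetramethyl-2,4,6-trioxocyclohexyl)butyl]caryophyllan-8-ol | C[C@@]12CC[C@@H]3[C@H](CC3(C)C)[C@](O)(CC[C@H]1O2)C[C@H](CC(C)C)C1C(=O)C(C)(C)C(=O)C(C)(C)C1=O | intermediate
10 | (1R,4R,5R,8S,9S,4′S)-4,5-epoxy-4′-isobutyl-6′,6′,8′,8′-tetramethyl-3′,4′-dihydrospiro[13-norcaryophyllane-8,2′-chromene]-5′,7′(6′H,8′H)-dione | C[C@@]12CC[C@@H]3[C@H](CC3(C)C)[C@]4(CC[C@H]1O2)C[C@H](CC(C)C)C1=C(O4)C(C)(C)C(=O)C(C)(C)C1=O | intermediate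
11 | 5-epi-tomentodione P, (1R,3Z,5R,8S,9S,4′S)-5-hydroxy-4′-isobutyl-6′,6′,8′,8′-tetramethyl-3′,4′-dihydrospiro[13-norcaryophyll-3-ene-8,2′-chromene]-5′,7′(6′H,8′H)-dione | C/C1=C/C[C@@H]2[C@H](CC2(C)C)[C@]2(CC[C@H]1O)C[C@H](CC(C)C)C1=C(O2)C(C)(C)C(=O)C(C)(C)C1=O | intermediate
12 | tomentodione P 4-nitrobenzoate, the (5S)-ester | C/C1=C/C[C@@H]2[C@H](CC2(C)C)[C@]2(CC[C@@H]1OC(=O)c3ccc(cc3)[N+](=O)[O-])C[C@H](CC(C)C)C1=C(O2)C(C)(C)C(=O)C(C)(C)C1=O | intermediate
13 | Tomentodione P, (1R,3Z,5S,8S,9S,4′S) | C/C1=C/C[C@@H]2[C@H](CC2(C)C)[C@]2(CC[C@@H]1O)C[C@H](CC(C)C)C1=C(O2)C(C)(C)C(=O)C(C)(C)C1=O | target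

**Totals**
Total step count: 7. Longest linear sequence: 6 (steps 1, 2, 3, 5, 6, 7; step 4 is the side branch).

**Three steps most likely to fail, each with a fallback**

The radical addition of step 5 is the weakest point. The hindered alkene may react slowly, so that 8 is simply reduced back to 7, and the diastereoselectivity at C4′ rests on a conformational model. The fallback swaps the roles of the two partners and sets out from 1. Epoxidation with mCPBA/NaHCO3 gives the diepoxide F3, and LiI/AcOH opens only the spiro-epoxide at its CH2 to give the iodohydrin F4. Separately, Knoevenagel condensation of 7 with isovaleraldehyde (piperidine, AcOH) gives the alkylidene trione F5. Bu3SnH/AIBN then adds the nucleophilic C13 radical from F4 to the electron-poor alkene of F5. This comes back to the route at 9, which is closed to 10 as before, but C4′ is then formed without control and the isomers must be separated at 10.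

The epoxide isomerisation of step 6 may instead abstract a proton from the C4 methyl group and give the exocyclic alkene, or the aluminium reagent may attack a carbonyl. The fallback sets out from 10. Cp2TiCl (trivalent titanium, made from Cp2TiCl2 and zinc dust) opens the epoxide by the radical route to the exocyclic allylic alcohol F6. Dess–Martin periodinane gives the exo-enone F7, and DBU moves the double bond into conjugation inside the ring to give the ring enone F8. Reduction with (R)-2-methyl-CBS-oxazaborolidine and catecholborane, under reagent control, then gives the 5S alcohol and comes back to the route at 13, bypassing 11 and 12.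

The osmylation of step 1 carries the configuration of the spiro carbon. If osmium adds to the other face, everything after it belongs to the wrong C8 series. The fallback brings in carbon instead of oxygen from the outer face and sets out from 1. Ozonolysis (O3, CH2Cl2/MeOH, −78 °C; Me2S) removes C13 and gives kobusone F1. The acetylide of 4-methylpent-1-yne (n-BuLi, CeCl3, THF, −78 °C) adds to the ketone, so that oxygen ends on the side opposite to the one an oxygen reagent would choose, and gives the propargylic alcohol F2. Semi-hydrogenation (H2, Pd/CaCO3 poisoned with Pb(OAc)2, quinoline) gives the (Z)-alkene and comes back to the route at 6.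

**Further compounds**
F1 | step 1 | kobusone, (1R,4R,5R,9S)-4,5-epoxy-13-norcaryophyllan-8-one | C[C@@]12CC[C@@H]3[C@H](CC3(C)C)C(=O)CC[C@H]1O2
F2 | step 1 | (1R,4R,5R,8R,9S)-4,5-epoxy-13-(3-methylbutylidyne)caryophyllan-8-ol | C[C@@]12CC[C@@H]3[C@H](CC3(C)C)[C@](O)(CC[C@H]1O2)C#CCC(C)C
F3 | step 5 | (1R,4R,5R,8R,9S)-4,5:8,13-diepoxycaryophyllane | C[C@@]12CC[C@@H]3[C@H](CC3(C)C)[C@]4(CC[C@H]1O2)CO4
F4 | step 5 | (1R,4R,5R,8R,9S)-4,5-epoxy-13-iodocaryophyllan-8-ol | C[C@@]12CC[C@@H]3[C@H](CC3(C)C)[C@](O)(CC[C@H]1O2)CI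
F5 | step 5 | 2,2,4,4-tetramethyl-6-(3-methylbutylidene)cyclohexane-1,3,5-trione | CC(C)CC=C1C(=O)C(C)(C)C(=O)C(C)(C)C1=O
F6 | step 6 | (1R,5R,8S,9S,4′S)-5-hydroxy-4′-isobutyl-6′,6′,8′,8′-tetramethyl-3′,4′-dihydrospiro[13-norcaryophyll-4(12)-ene-8,2′-chromene]-5′,7′(6′H,8′H)-dione | C=C1CC[C@@H]2[C@H](CC2(C)C)[C@]2(CC[C@H]1O)C[C@H](CC(C)C)C1=C(O2)C(C)(C)C(=O)C(C)(C)C1=O
F7 | step 6 | (1R,8S,9S,4′S)-4′-isobutyl-6′,6′,8′,8′-tetramethyl-3′,4′-dihydrospiro[13-norcaryophyll-4(12)-ene-8,2′-chromene]-5,5′,7′(6′H,8′H)-trione | C=C1CC[C@@H]2[C@H](CC2(C)C)[C@]2(CCC1=O)C[C@H](CC(C)C)C1=C(O2)C(C)(C)C(=O)C(C)(C)C1=O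
F8 | step 6 | (1R,3Z,8S,9S,4′S)-4′-isobutyl-6′,6′,8′,8′-tetramethyl-3′,4′-dihydrospiro[13-norcaryophyll-3-ene-8,2′-chromene]-5,5′,7′(6′H,8′H)-trione | C/C1=C/C[C@@H]2[C@H](CC2(C)C)[C@]2(CCC1=O)C[C@H](CC(C)C)C1=C(O2)C(C)(C)C(=O)C(C)(C)C1=O
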